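Numbering: C1 lactone carbonyl, C2 its CH2, C3 peroxy methine, C4 lactone-oxygen quaternary carbon, C5 ring CH2, C6 peroxy quaternary carbon, C7–C18 the chain.
Enabling feature: the 1,2-dioxane (O–O, C3, C4, C5, C6) and the γ-lactone (O, C1, C2, C3, C4) share only the C3–C4 bond, so a C6–OOH and a C4–OH can both add to a vinyl group on C4 (C3=C2), with C1 supplied by CO.
Retrosynthesis: O–C3, C2–C1 and C1–O(C4) are cut together (hydroperoxy vinyl carbinol 14 + CO), then C6–OO (diene 12), C2–C3 (epoxide 11 + sulfonium methylide), C5–C6 (alkenyl Grignard 9 + glycidyl tosylate 8) and C7–C8 (2,3-dibromopropene + Grignard 5).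
Forward: C7–C8, then C5–C6, then C2, then the peroxide; both rings close in the last step, the dioxane first by peroxypalladation and the lactone second by acyl capture.
Stereochemistry: C4 comes from (R)-2-methylglycidol and is never touched; C6 forms without control in the radical peroxidation and the (S) epimer is selected by chromatography; C3 is fixed in the cascade, where only the cis-fused arrangement can lactonise.

Key step: step 8

Assumption: oxygen capture by the C6 radical in step 7 is taken to be unbiased by the remote C4 centre, so both C6 epimers are expected and the route relies on their chromatographic separation.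

Step 1
Reactants: 1 11-phenylundecanoic acid
Product: 2 11-phenylundecan-1-ol
Conditions: LiAlH4, THF, 0 °C to reflux
Reagents that add atoms: none
Why: Hydride reduction of a carboxylic acid to the primary alcohol is routine and the remote phenyl ring is inert.

Step 2
Reactants: 2 11-phenylundecan-1-ol
Product: 3 (11-bromoundecyl)benzene
Conditions: CBr4, PPh3, CH2Cl2, 0 °C to rt
Reagents that add atoms: carbon tetrabromide, BrC(Br)(Br)Br
Why: The Appel reaction converts an unhindered primary alcohol into the bromide under neutral conditions.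

Step 3
Reactants: 3 (11-bromoundecyl)benzene; 4 2,3-dibromoprop-1-ene
Product: 6 2-bromo-14-phenyltetradec-1-ene, via 11-phenylundecylmagnesium bromide 5 (not isolated)
Conditions: Mg, THF, rt; then 4, CuI (5 mol%), THF, −10 °C to rt
Reagents that add atoms: none
Why: Copper-assisted allylic substitution by the primary Grignard reagent (SN2 and SN2′ give the same product) leaves the vinylic bromide untouched, a standard entry to 2-bromo-1-alkenes.

Step 4
Reactants: 7 (R)-2-methylglycidol
Product: 8 (S)-(2-methyloxiran-2-yl)methyl 4-methylbenzenesulfonate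
Conditions: TsCl, Et3N, DMAP (cat.), CH2Cl2, 0 °C
Reagents that add atoms: p-toluenesulfonyl chloride, Cc1ccc(cc1)S(Cl)(=O)=O
Why: O-Sulfonylation of the primary hydroxyl does not involve the quaternary stereocentre, whose descriptor changes from R to S only because CH2OTs outranks the ring CH2.

Step 5
Reactants: 6 2-bromo-14-phenyltetradec-1-ene; 8 (S)-(2-methyloxiran-2-yl)methyl 4-methylbenzenesulfonate
Product: 11 (2S)-2-methyl-2-(2-methylidene-14-phenyltetradecyl)oxirane, via alkenylmagnesium bromide 9 (not isolated), via hydroxy tosylate 10 (not isolated)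
Conditions: 6, Mg, THF, 45 °C; CuI (10 mol%), 8, THF, −30 °C; aq. NH4Cl; then K2CO3, MeOH, rt
Reagents that add atoms: none
Why: Copper-catalysed Grignard opening of the 2,2-disubstituted epoxide at its CH2 terminus (the neopentyl-type tosylate resists direct SN2), then Williamson closure of the tertiary alkoxide onto CH2OTs, moves the oxirane to the other arm without touching the quaternary carbon, so C4 keeps the glycidol configuration.

Step 6
Reactants: 11 (2S)-2-methyl-2-(2-methylidene-14-phenyltetradecyl)oxirane
Product: 12 (3S)-3-methyl-5-methylidene-17-phenylheptadec-1-en-3-ol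
Conditions: Me3S+ I− (3 equiv), n-BuLi (2.9 equiv), THF, −10 °C to rt
Reagents that add atoms: trimethylsulfonium iodide, C[S+](C)C.[I-]
Why: Dimethylsulfonium methylide opens the oxirane at CH2 and further ylide triggers loss of dimethyl sulfide from the betaine (epoxide to one-carbon-homologated allylic alcohol), giving the tertiary vinyl carbinol with C4 unchanged.

Step 7
Reactants: 12 (3S)-3-methyl-5-methylidene-17-phenylheptadec-1-en-3-ol
Product: 14 (3S,5S)-5-hydroperoxy-3,5-dimethyl-17-phenylheptadec-1-en-3-ol, via triethylsilyl peroxide 13 (not isolated)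
Conditions: Co(thd)2 (10 mol%), Et3SiH, O2 (1 atm), ClCH2CH2Cl, rt; then TBAF, THF, 0 °C; chromatography
Reagents that add atoms: dioxygen, O=O
Why: In the Mukaiyama–Isayama hydroperoxysilylation cobalt hydride transfers a hydrogen atom to the CH2 of the more electron-rich 1,1-disubstituted alkene, the tertiary radical captures O2 and is silylated, and fluoride frees the hydroperoxide; the radical is expected to be attacked on both faces, so the C5 epimers (C6 of the target) are separated and the (3S,5S) isomer is taken on.

Step 8
Reactants: 14 (3S,5S)-5-hydroperoxy-3,5-dimethyl-17-phenylheptadec-1-en-3-ol; 15 carbon monoxide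
Product: 16 plakortolide L
Conditions: PdCl2(MeCN)2 (10 mol%), p-benzoquinone (2 equiv), CO (1 atm), THF, 0 °C to rt
Reagents that add atoms: none
Why: Proposed new method: Pd(II) coordinates the vinyl group, the C6 hydroperoxide oxygen adds to the internal carbon C3 (6-exo-trig peroxypalladation, closing the 1,2-dioxane), the primary C2–Pd bond inserts CO faster than it loses β-hydride, and the C4 hydroxyl is acylated by the acyl-palladium (5-exo-trig, closing the γ-lactone), the released Pd(0) being reoxidised by benzoquinone. The closest known reaction types are the Pd(II) oxycarbonylation–lactonisation of pent-4-ene-1,3-diols to cis-fused tetrahydrofuran γ-lactones and the Pd(II)-catalysed 6-exo cyclisation of unsaturated tertiary hydroperoxides to 1,2-dioxanes; their union, with a hydroperoxide as first nucleophile under CO, is the untested part. The new stereocentre C3 is controlled by C4: only the C3 epimer whose CH2–Pd arm is cis to the C4 oxygen can lactonise, and the chair with that arm equatorial, the C4 hydroxyl axial and bound to palladium and the C6 chain equatorial leads to it, which corresponds to (3S). Reversible peroxypalladation should drain the trans epimer through this irreversible exit. The step needs exo rather than 7-endo attack, CO capture before β-hydride loss and an intact O–O bond; Markovnikov addition to a monosubstituted alkene, fast insertion into a primary alkyl–palladium under CO, the two quaternary carbons of the tether and the absence of copper(I), phosphines or other reductants are expected to secure these.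

Compound list
1 | 11-phenylundecanoic acid | OC(=O)CCCCCCCCCCc1ccccc1 | starting material
2 | 11-phenylundecan-1-ol | OCCCCCCCCCCCc1ccccc1 | intermediate
3 | (11-bromoundecyl)benzene | BrCCCCCCCCCCCc1ccccc1 | intermediate
4 | 2,3-dibromoprop-1-ene | C=C(Br)CBr | starting material
5 | 11-phenylundecylmagnesium bromide | Br[Mg]CCCCCCCCCCCc1ccccc1 | intermediate
6 | 2-bromo-14-phenyltetradec-1-ene | C=C(Br)CCCCCCCCCCCCc1ccccc1 | intermediate
7 | (R)-2-methylglycidol | C1[C@](CO)(C)O1 | starting material
8 | (S)-(2-methyloxiran-2-yl)methyl 4-methylbenzenesulfonate | Cc1ccc(cc1)S(=O)(=O)OC[C@@]1(C)OC1 | intermediate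
9 | (14-phenyltetradec-1-en-2-yl)magnesium bromide | C=C([Mg]Br)CCCCCCCCCCCCc1ccccc1 | intermediate
10 | (2S)-2-hydroxy-2-methyl-4-methylidene-16-phenylhexadecyl 4-methylbenzenesulfonate | Cc1ccc(cc1)S(=O)(=O)OC[C@@](C)(O)CC(=C)CCCCCCCCCCCCc1ccccc1 | intermediate
11 | (2S)-2-methyl-2-(2-methylidene-14-phenyltetradecyl)oxirane | C=C(CCCCCCCCCCCCc1ccccc1)C[C@@]1(C)CO1 | intermediate
12 | (3S)-3-methyl-5-methylidene-17-phenylheptadec-1-en-3-ol | C=C[C@@](C)(O)CC(=C)CCCCCCCCCCCCc1ccccc1 | intermediate
13 | (3S,5S)-3,5-dimethyl-17-phenyl-5-[(triethylsilyl)peroxy]heptadec-1-en-3-ol | C=C[C@@](C)(O)C[C@@](C)(OO[Si](CC)(CC)CC)CCCCCCCCCCCCc1ccccc1 | intermediate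
14 | (3S,5S)-5-hydroperoxy-3,5-dimethyl-17-phenylheptadec-1-en-3-ol | C=C[C@@](C)(O)C[C@@](C)(OO)CCCCCCCCCCCCc1ccccc1 | intermediate
15 | carbon monoxide | [C-]#[O+] | starting material
16 | plakortolide L | C[C@]1(CCCCCCCCCCCCc2ccccc2)C[C@]2(C)OC(=O)C[C@@H]2OO1 | target

Total step count: 8. Longest linear sequence: 7 steps (1, 2, 3, 5, 6, 7, 8, from 11-phenylundecanoic acid); step 4 is the only side branch.

Steps most likely to fail

Step 8 (Proposed new method). The hydroperoxide may act as an oxidant rather than a nucleophile: it could reoxidise Pd(0), oxidise CO, or cause Wacker-type ketone formation at the vinyl group. Palladium may also precipitate under CO before turnover. The fallback uses known chemistry, sets out from 12 and returns at 16. The lithium alkoxide of 12 (n-BuLi, THF, −78 °C) is acylated with acryloyl chloride to (3S)-3-methyl-5-methylidene-17-phenylheptadec-1-en-3-yl prop-2-enoate F1. Ring-closing metathesis (second-generation Grubbs catalyst, CH2Cl2, 40 °C), in which the 1,1-disubstituted alkene is a spectator, should give the butenolide (5S)-5-methyl-5-(2-methylidene-14-phenyltetradecyl)furan-2(5H)-one F2. Mukaiyama–Isayama hydroperoxysilylation of the remaining electron-rich alkene should give (5S)-5-methyl-5-{(2S)-2-methyl-14-phenyl-2-[(triethylsilyl)peroxy]tetradecyl}furan-2(5H)-one F3 together with its side-chain epimer. Fluoride should release (5S)-5-[(2S)-2-hydroperoxy-2-methyl-14-phenyltetradecyl]-5-methylfuran-2(5H)-one F4. Diethylamine in trifluoroethanol should then close the 1,2-dioxane by intramolecular peroxy-Michael addition to the butenolide, which for geometric reasons can only give the cis-fused lactone 16, freed from its C6 epimer by chromatography.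

Step 7. Hydrogen-atom transfer to the vinyl group and capture of the C5 peroxyl radical by that group may compete with the wanted path. The unbiased oxygen capture also leaves epimers that may separate poorly as open-chain hydroperoxides; any residue would be removed after step 8, where the epimers are rigid bicycles. No known method is offered that controls this centre. The fallback removes the competing alkene and hydroxyl chemistry by making the peroxide before the vinyl group exists; it sets out from 7 and 6 (as Grignard 9) and returns at 13. 7 is protected (NaH, 4-methoxybenzyl chloride, THF) as (2S)-2-{[(4-methoxyphenyl)methoxy]methyl}-2-methyloxirane F5. Copper-catalysed opening with 9 should give (2S)-1-[(4-methoxyphenyl)methoxy]-2-methyl-4-methylidene-16-phenylhexadecan-2-ol F6. Hydroperoxysilylation of its only alkene should give (2S,4S)-1-[(4-methoxyphenyl)methoxy]-2,4-dimethyl-16-phenyl-4-[(triethylsilyl)peroxy]hexadecan-2-ol F7 and its C4 epimer. DDQ should unmask (2S,4S)-2,4-dimethyl-16-phenyl-4-[(triethylsilyl)peroxy]hexadecane-1,2-diol F8. Dess–Martin oxidation of the primary alcohol should give (2S,4S)-2-hydroxy-2,4-dimethyl-16-phenyl-4-[(triethylsilyl)peroxy]hexadecanal F9. Wittig methylenation (Ph3P=CH2, THF, −78 to 0 °C) should give 13, which re-enters step 7 at the fluoride stage.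

Step 5. Alkenyl transfer to the hindered oxirane CH2 may be slow. Magnesium bromide could then open the epoxide to a bromohydrin, the organometallic could attack the sulfonate, and the product epoxide could be opened a second time. The fallback separates the coupling from the epoxide shift; it sets out from 7 and 6 and returns at 10. 7 is silylated (TBDPSCl, imidazole) to tert-butyl{[(2S)-2-methyloxiran-2-yl]methoxy}diphenylsilane F10. The alkenyllithium from 6 (t-BuLi, Et2O, −78 °C) with BF3·OEt2 should open it at CH2 to (2S)-1-[(tert-butyldiphenylsilyl)oxy]-2-methyl-4-methylidene-16-phenylhexadecan-2-ol F11. TBAF should give (2S)-2-methyl-4-methylidene-16-phenylhexadecane-1,2-diol F12. Tosylation of the primary hydroxyl only (TsCl, pyridine, 0 °C) should give 10, which closes to 11 with K2CO3 in MeOH as in step 5.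

Further compounds
F1 | step 8 | (3S)-3-methyl-5-methylidene-17-phenylheptadec-1-en-3-yl prop-2-enoate | C=CC(=O)O[C@](C)(C=C)CC(=C)CCCCCCCCCCCCc1ccccc1
F2 | step 8 | (5S)-5-methyl-5-(2-methylidene-14-phenyltetradecyl)furan-2(5H)-one | O=C1C=C[C@](C)(CC(=C)CCCCCCCCCCCCc2ccccc2)O1
F3 | step 8 | (5S)-5-methyl-5-{(2S)-2-methyl-14-phenyl-2-[(triethylsilyl)peroxy]tetradecyl}furan-2(5H)-one | O=C1C=C[C@](C)(C[C@@](C)(OO[Si](CC)(CC)CC)CCCCCCCCCCCCc2ccccc2)O1
F4 | step 8 | (5S)-5-[(2S)-2-hydroperoxy-2-methyl-14-phenyltetradecyl]-5-methylfuran-2(5H)-one | O=C1C=C[C@](C)(C[C@@](C)(OO)CCCCCCCCCCCCc2ccccc2)O1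
F5 | step 7 | (2S)-2-{[(4-methoxyphenyl)methoxy]methyl}-2-methyloxirane | COc1ccc(COC[C@@]2(C)OC2)cc1
F6 | step 7 | (2S)-1-[(4-methoxyphenyl)methoxy]-2-methyl-4-methylidene-16-phenylhexadecan-2-ol | COc1ccc(COC[C@@](C)(O)CC(=C)CCCCCCCCCCCCc2ccccc2)cc1
F7 | step 7 | (2S,4S)-1-[(4-methoxyphenyl)methoxy]-2,4-dimethyl-16-phenyl-4-[(triethylsilyl)peroxy]hexadecan-2-ol | COc1ccc(COC[C@@](C)(O)C[C@@](C)(OO[Si](CC)(CC)CC)CCCCCCCCCCCCc2ccccc2)cc1
F8 | step 7 | (2S,4S)-2,4-dimethyl-16-phenyl-4-[(triethylsilyl)peroxy]hexadecane-1,2-diol | OC[C@@](C)(O)C[C@@](C)(OO[Si](CC)(CC)CC)CCCCCCCCCCCCc1ccccc1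
F9 | step 7 | (2S,4S)-2-hydroxy-2,4-dimethyl-16-phenyl-4-[(triethylsilyl)peroxy]hexadecanal | O=C[C@@](C)(O)C[C@@](C)(OO[Si](CC)(CC)CC)CCCCCCCCCCCCc1ccccc1
F10 | step 5 | tert-butyl{[(2S)-2-methyloxiran-2-yl]methoxy}diphenylsilane | CC(C)(C)[Si](OC[C@@]1(C)OC1)(c1ccccc1)c1ccccc1
F11 | step 5 | (2S)-1-[(tert-butyldiphenylsilyl)oxy]-2-methyl-4-methylidene-16-phenylhexadecan-2-ol | CC(C)(C)[Si](OC[C@@](C)(O)CC(=C)CCCCCCCCCCCCc1ccccc1)(c1ccccc1)c1ccccc1
F12 | step 5 | (2S)-2-methyl-4-methylidene-16-phenylhexadecane-1,2-diol | OC[C@@](C)(O)CC(=C)CCCCCCCCCCCCc1ccccc1
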